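In a one-step world the limiting reagent, the reactant charged short, gives the yield by subtraction; here several steps want the same partner, so the examination is about who gets it.

| flask | left-handed substrate | right-handed substrate | partner | protic impurity | remark | time |
|---|---|---|---|---|---|---|
| ash | 0.20 M | 0.20 M | 0.60 equiv | 0.020 M | the very flask that is asked about, followed so far |  |
| oak | 0.20 M | 0.20 M | 0.30 equiv | 0.020 M | run made earlier |  |
| flask | 0.20 M | 0.20 M | 0.600 equiv | 0.0200 M |  | 2.5 d |

- ash (time / h: left-handed substrate / %, left-handed product / %): 6.00: 26.9, 23.2; 12.0: 24.9, 23.6; 20.0: 25.8, 24.3; 25.0: 25.7, 24.1; 30.0: 26.3, 23.8
- oak (time / h: left-handed substrate / %, left-handed product / %): 8.00: 40.0, 9.6; 15.0: 38.8, 10.8; 25.0: 40.3, 11.1; 30.0: 39.1, 9.4; 40.0: 41.3, 7.4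

(scatter of a reading: 1 percentage point)

- partner is single-handed; left-handed substrate and right-handed substrate are mirror images of each other, charged as a racemate, each of them at the stated concentration
- steps under discussion: partner + right-handed substrate -> right-handed product; partner + protic impurity -> quenched reagent; partner + left-handed substrate -> left-handed product
- the reaction counts as stopped when no species that holds the left-handed substrate and right-handed substrate together changes by six tenths of a point or more over the second half of the time
- the handed part of partner does not stay in what it makes, so the products of the two hands are mirror images too

1. the state of affairs at 2.5 d: stopped, and by what, or still going (it is still moving / forward and back rates have come level / the partner has run out first / all of the left-handed substrate has reacted)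
2. share of the left-handed substrate and right-handed substrate together used up at 2.5 d
3. left-handed product at 2.5 d, in percent of the left-handed substrate and right-handed substrate together charged
4. right-handed substrate at 2.5 d, in percent of the left-handed substrate and right-handed substrate together charged

**What do the runs show?** In the ash run, left-handed product already reads 23.2% at 6.00 h and stays level, and the asked time is ten times that first reading. I therefore count amounts, not time.

**Count what?** The partner budget is 25.0% for this flask: partner charged minus protic impurity, in percent of both substrates together. For the oak run it is 10.0%. The mean readings of left-handed product are 23.8% in ash and 9.66% in oak.

**But nobody read the right-handed substrate. Why leave it out?** From oak to ash the partner rises by 15.0% of the substrates, and the mean left-handed product rises by 14.1%. With a scatter of 1 percentage point per reading, the right hand shows no measurable share. So I commit to this: partner exhausted, conversion and left-handed product near the budget, right-handed substrate near 50.0%.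

**And the forecast?** It agrees on the stop, the partner has run out first, and stands near my reckoning on left-handed product, 23.8%, but differs from it on conversion, 55%, and on right-handed substrate, 18.8%. Its ground: “I take equiv as relative to the whole racemate, which is my assumption.”

The flask gives: the partner has run out first, with partner at 0% of its charge, conversion 25.0%, left-handed product 24.7%, right-handed substrate 49.7%.

    partner + right-handed substrate → right-handed product (k = 4.39 × 10⁻⁴ M⁻¹ min⁻¹)
    partner + protic impurity → quenched reagent (k = 1.62 M⁻¹ min⁻¹)
    partner + left-handed substrate → left-handed product (k = 0.0505 M⁻¹ min⁻¹)

The selectivity factor, the left-handed constant over the right-handed one, is 115. Against the budget of 25.0%, the flask holds 24.7% of left-handed product and 0.295% of right-handed product.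

In the neighbour flask with 1.50 equiv of partner, the budget grows to 70.0%, more than the 50.0% of left-handed substrate, so partner should outlast that hand. Computed, that neighbour has left-handed substrate at 0%, left-handed product 50.0%, right-handed product 5.54%, and partner at 19.3% of its charge.

The earlier runs and the new flask were generated by integration for an exercise, noise included.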